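Ring B (eight-membered) is read as a masked cycloocta-1,5-diene: its tetrasubstituted C5=C6 alkene and the methylene-bearing C1 are 1,5-related (numbering below). Everything rests on an intramolecular nickel-catalysed [4+4] cycloaddition of two 1,3-dienes held on a trans-disubstituted ring D cyclopentanone. In one operation it forms C7–C15 (the ring B/ring C fusion bond) and C3–C4 (ring B CH2 to the ring A/ring B fusion CH), closes rings B and C and sets C4, C7 and C15. The precursor carries a (3-methylcyclopentenyl)propenyl diene (ring A) and a 2-(silyloxymethyl)butadienyl arm; the allylic alcohol so formed is later transposed reductively into the exocyclic methylene.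

Key step: step 13

Working numbering used in names and explanations: ring B = C1 (bears the exocyclic CH2), C2, C3, C4, C5, C6 (methyl), C7, C15; ring A = C4, C5, C16, C17, C18 (methyl); ring C = C7, C8, C9, C13, C14, C15; ring D = C9, C10 (isopropyl), C11, C12 (hydroxyl), C13 (methyl). In this numbering the target is 4S,7S,9S,10S,12R,13R,15S,18S.

Assumption on the chemistry: in step 1 the antipode of p-tol-BINAP is chosen that gives the 3S product; the sense of induction is to be confirmed on an aliquot hydrolysed to the known 3-methylcyclopentanone.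

Step 1
Reactants: 1 3-methylcyclopent-2-en-1-one
Product: 4 (3S)-3-methylcyclopent-1-en-1-yl trifluoromethanesulfonate, via bis(enoxy)diphenylsilane 2 (not isolated), via lithium enolate 3 (not isolated)
Conditions: CuCl (5 mol%), NaOt-Bu (5 mol%), p-tol-BINAP (5 mol%), Ph2SiH2 (0.55 equiv), toluene, 0 °C; then MeLi, THF, 0 °C; then N-(5-chloropyridin-2-yl)bis(trifluoromethanesulfonimide), −78 °C → rt
Reagents that add atoms: N-(5-chloropyridin-2-yl)bis(trifluoromethanesulfonimide), FC(F)(F)S(=O)(=O)N(c1ccc(Cl)cn1)S(=O)(=O)C(F)(F)F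
Why: Copper hydride asymmetric conjugate reduction should set the methyl-bearing centre (later C18) under ligand control and leave the enol silane regiospecifically on the side of that centre, so that Si–O cleavage and O-triflation of the lithium enolate fix the later C4=C5 double bond.

Step 2
Reactants: 4 (3S)-3-methylcyclopent-1-en-1-yl trifluoromethanesulfonate
Product: 5 (3S)-1-ethynyl-3-methylcyclopent-1-ene
Conditions: HC≡CMgBr, ZnBr2, Pd(PPh3)4 (3 mol%), THF, 0 °C → rt
Reagents that add atoms: ethynylmagnesium bromide, C#C[Mg]Br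
Why: Negishi alkynylation of an alkenyl triflate with ethynylzinc bromide should give the terminal enyne without touching the stereocentre.

Step 3
Reactants: 5 (3S)-1-ethynyl-3-methylcyclopent-1-ene
Product: 7 (3S)-1-[(1E)-1-iodoprop-1-en-2-yl]-3-methylcyclopent-1-ene, via alkenylalane 6 (not isolated)
Conditions: Me3Al, Cp2ZrCl2 (25 mol%), CH2Cl2, 0 °C → rt; then I2, THF, −30 °C
Reagents that add atoms: trimethylaluminium, C[Al](C)C; iodine, [I][I]
Why: Zirconium-catalysed syn-carboalumination (Negishi carbometallation) puts methyl on the inner and aluminium on the terminal alkyne carbon, and iodinolysis with retention should give the E dienyl iodide with iodine cis to the new methyl.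

Step 4
Reactants: 8 4-chlorobut-2-yn-1-ol
Product: 9 tert-butyl[(4-chlorobut-2-yn-1-yl)oxy]dimethylsilane
Conditions: TBSCl, imidazole, CH2Cl2, 0 °C → rt
Reagents that add atoms: tert-butyldimethylsilyl chloride, CC(C)(C)[Si](C)(C)Cl
Why: Standard silylation of a primary alcohol; the propargylic chloride is not affected.

Step 5
Reactants: 10 (4R)-4-[(tert-butyldimethylsilyl)oxy]cyclopent-2-en-1-one
Product: 12 (4S)-4-isopropylcyclopent-2-en-1-one, via silyloxy ketone 11 (not isolated)
Conditions: i-PrMgCl, CuBr·SMe2 (10 mol%), THF, −78 °C; aq. NH4Cl; then DBU, CH2Cl2, 0 °C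
Reagents that add atoms: isopropylmagnesium chloride, CC(C)[Mg]Cl
Why: Copper-catalysed 1,4-addition should occur anti to the silyloxy group, and E1cB loss of silanolate from the crude adduct transposes the enone, so the 4R centre of 10 is relayed to the isopropyl-bearing centre (later C10).

Step 6
Reactants: 12 (4S)-4-isopropylcyclopent-2-en-1-one
Product: 13 (4S)-2-iodo-4-isopropylcyclopent-2-en-1-one
Conditions: I2, pyridine, CH2Cl2, 0 °C → rt
Reagents that add atoms: iodine, [I][I]
Why: α-Iodination of the enone by pyridine-promoted addition–elimination of iodine, under which the γ-stereocentre is not enolised.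

Step 7
Reactants: 13 (4S)-2-iodo-4-isopropylcyclopent-2-en-1-one
Product: 14 (4S)-4-isopropyl-2-methylcyclopent-2-en-1-one
Conditions: SnMe4, Pd2(dba)3 (2.5 mol%), AsPh3, CuI, NMP, 80 °C
Reagents that add atoms: tetramethylstannane, C[Sn](C)(C)C
Why: Stille coupling of the α-iodoenone under neutral conditions should install the later C13 methyl without risk to the γ-stereocentre.

Step 8
Reactants: 14 (4S)-4-isopropyl-2-methylcyclopent-2-en-1-one; 9 tert-butyl[(4-chlorobut-2-yn-1-yl)oxy]dimethylsilane
Product: 17 (2R,3S,4S)-2-{4-[(tert-butyldimethylsilyl)oxy]but-2-yn-1-yl}-3-ethenyl-4-isopropyl-2-methylcyclopentan-1-one, via silyl enol ether 15 (not isolated), via lithium enolate 16 (not isolated)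
Conditions: vinylMgBr, CuBr·SMe2 (10 mol%), TMSCl, THF, −78 °C; then MeLi, THF, 0 °C; then 9, LiI, DMPU, −40 → 0 °C
Reagents that add atoms: vinylmagnesium bromide, C=C[Mg]Br
Why: In this three-component conjugate addition–enolate alkylation the vinyl cuprate should add anti to the isopropyl group (sets C9) and the regiodefined enolate should be alkylated anti to the new vinyl group (sets quaternary C13 with methyl cis to vinyl).

Step 9
Reactants: 17 (2R,3S,4S)-2-{4-[(tert-butyldimethylsilyl)oxy]but-2-yn-1-yl}-3-ethenyl-4-isopropyl-2-methylcyclopentan-1-one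
Product: 19 (2R,3S,4S)-2-{4-[(tert-butyldimethylsilyl)oxy]but-2-yn-1-yl}-3-(hydroxymethyl)-4-isopropyl-2-methylcyclopentan-1-one, via keto aldehyde 18 (not isolated)
Conditions: O3, CH2Cl2, −78 °C; PPh3; then MeOH, NaBH4, −78 °C
Reagents that add atoms: ozone, [O-][O+]=O
Why: Ozonolysis should cleave the terminal alkene much faster than the internal alkyne, and borohydride at low temperature reduces the aldehyde but not the hindered α-quaternary cyclopentanone, leaving C8 as a hydroxymethyl group.

Step 10
Reactants: 19 (2R,3S,4S)-2-{4-[(tert-butyldimethylsilyl)oxy]but-2-yn-1-yl}-3-(hydroxymethyl)-4-isopropyl-2-methylcyclopentan-1-one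
Product: 20 (2R,3S,4S)-2-{4-[(tert-butyldimethylsilyl)oxy]but-2-yn-1-yl}-3-(iodomethyl)-4-isopropyl-2-methylcyclopentan-1-one
Conditions: I2, PPh3, imidazole, CH2Cl2, 0 °C → rt
Reagents that add atoms: iodine, [I][I]
Why: Appel-type iodination of the primary alcohol by SN2 displacement of the alkoxyphosphonium ion.

Step 11
Reactants: 20 (2R,3S,4S)-2-{4-[(tert-butyldimethylsilyl)oxy]but-2-yn-1-yl}-3-(iodomethyl)-4-isopropyl-2-methylcyclopentan-1-one; 7 (3S)-1-[(1E)-1-iodoprop-1-en-2-yl]-3-methylcyclopent-1-ene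
Product: 22 (2R,3S,4S)-2-{4-[(tert-butyldimethylsilyl)oxy]but-2-yn-1-yl}-4-isopropyl-2-methyl-3-{(2E)-3-[(3S)-3-methylcyclopent-1-en-1-yl]but-2-en-1-yl}cyclopentan-1-one, via alkylzinc iodide 21 (not isolated)
Conditions: Zn dust (TMSCl-activated), LiCl, THF, 40 °C; then 7, Pd(dppf)Cl2 (5 mol%), THF, 50 °C
Reagents that add atoms: none
Why: Negishi coupling: zinc should insert into the primary C–I bond in the presence of ketone, alkyne and silyl ether, and palladium couples the alkylzinc with the dienyl iodide with retention of the E geometry (C8 cis to the C6 methyl).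

Step 12
Reactants: 22 (2R,3S,4S)-2-{4-[(tert-butyldimethylsilyl)oxy]but-2-yn-1-yl}-4-isopropyl-2-methyl-3-{(2E)-3-[(3S)-3-methylcyclopent-1-en-1-yl]but-2-en-1-yl}cyclopentan-1-one
Product: 24 (2R,3S,4S)-2-[(2Z)-3-{[(tert-butyldimethylsilyl)oxy]methyl}penta-2,4-dien-1-yl]-4-isopropyl-2-methyl-3-{(2E)-3-[(3S)-3-methylcyclopent-1-en-1-yl]but-2-en-1-yl}cyclopentan-1-one, via alkenylstannane 23 (not isolated)
Conditions: Bu3SnH, Pd(PPh3)2Cl2 (3 mol%), THF, 0 °C → rt; then vinyl bromide, Pd2(dba)3 (2 mol%), P(2-furyl)3, CuI, 50 °C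
Reagents that add atoms: vinyl bromide, C=CBr
Why: Palladium-catalysed syn-hydrostannation should place tin on the alkyne carbon next to the CH2OTBS group (oxygen-substituted side, remote from the neopentyl-like C14), and the one-pot Stille coupling proceeds with retention, giving the diene with C14 trans to the new vinyl group.

Step 13
Reactants: 24 (2R,3S,4S)-2-[(2Z)-3-{[(tert-butyldimethylsilyl)oxy]methyl}penta-2,4-dien-1-yl]-4-isopropyl-2-methyl-3-{(2E)-3-[(3S)-3-methylcyclopent-1-en-1-yl]but-2-en-1-yl}cyclopentan-1-one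
Product: 25 tetracyclic ketone (4S,7S,9S,10S,13R,15S,18S; C1=C2 and C5=C6 double bonds, CH2OTBS on C1, C12 ketone)
Conditions: Ni(cod)2 (20 mol%), PPh3 (40 mol%), toluene, 60 → 85 °C
Reagents that add atoms: none
Why: Zerovalent nickel binds both dienes and couples their tethered termini (oxidative cyclisation, C7–C15) to a bis(allyl) complex of divalent nickel, and reductive elimination between the two distal allyl termini (C3–C4) releases the cis,cis-cycloocta-1,5-diene; the closest known reaction type is the nickel-catalysed intramolecular [4+4] cycloaddition of bis-dienes with a four-atom tether, which gives trans-fused bicyclo[6.4.0] systems. Ring C closes in the C–C coupling step as a six-membered ring with both diene units exocyclic to it (chair-like, both allyl units equatorial on the trans-disubstituted cyclopentane), and ring B closes as the eight-membered ring by allyl–allyl reductive elimination (formal 4π+4π mode). C7 and C15 are therefore set by the resident C9 and C13 centres (H7 syn to H9, H15 syn to the C13 methyl, trans B/C fusion), and C4 is set relative to C7 because nickel stays on one face of the E-configured ring A diene, so both new bonds enter that diene suprafacially (H4 cis to H7). The step needs periselectivity for [4+4] over [4+2] and [2+2], which the substituents on the inner diene carbons (C6 methyl, C1 silyloxymethyl) should secure because every alternative reductive elimination would create a quaternary carbon. It also needs the tether to override the modest bias of the C18 methyl, which lies on the cyclopentene face that C3 must approach; this is the main uncertainty.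

Step 14
Reactants: 25 tetracyclic ketone
Product: 26 tetracyclic 12R alcohol (hydroxyl cis to the C13 methyl; CH2OTBS on C1)
Conditions: NaBH4, MeOH/THF, −20 → 0 °C
Reagents that add atoms: none
Why: Hydride reduction of the ring D ketone should occur from the face anti to the axial C13 methyl of the trans-hydrindane, as in 17-oxo steroids, giving the 12R alcohol.

Step 15
Reactants: 26 tetracyclic 12R alcohol
Product: 27 tetracyclic diol (CH2OH on C1, 12R hydroxyl)
Conditions: TBAF, THF, rt
Reagents that add atoms: none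
Why: Fluoride-mediated desilylation of the primary allylic silyl ether.

Step 16
Reactants: 27 tetracyclic diol
Product: 30 CNP0510481.1 (target), via sulfonylhydrazine adduct 28 (not isolated), via allylic diazene 29 (not isolated)
Conditions: 2-nitrobenzenesulfonylhydrazide, PPh3, DEAD, N-methylmorpholine, −30 °C → rt
Reagents that add atoms: none
Why: Reductive 1,3-transposition of the allylic alcohol: Mitsunobu displacement at the primary allylic carbon (the neopentyl-type C12 alcohol should not react), loss of sulfinic acid and retro-ene extrusion of N2 from the diazene deliver hydrogen to C2 and move the double bond to the exocyclic C1 position.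

Compound list
1 | 3-methylcyclopent-2-en-1-one | CC1=CC(=O)CC1 | starting material
2 | bis{[(3S)-3-methylcyclopent-1-en-1-yl]oxy}diphenylsilane | C[C@@H]1C=C(O[Si](OC2=C[C@@H](C)CC2)(c2ccccc2)c2ccccc2)CC1 | intermediate
3 | lithium (3S)-3-methylcyclopent-1-en-1-olate | C[C@@H]1C=C(O[Li])CC1 | intermediate
4 | (3S)-3-methylcyclopent-1-en-1-yl trifluoromethanesulfonate | C[C@@H]1C=C(OS(=O)(=O)C(F)(F)F)CC1 | intermediate
5 | (3S)-1-ethynyl-3-methylcyclopent-1-ene | C[C@@H]1C=C(C#C)CC1 | intermediate
6 | dimethyl{(1E)-2-[(3S)-3-methylcyclopent-1-en-1-yl]prop-1-en-1-yl}alumane | C[C@@H]1C=C(CC1)/C(C)=C/[Al](C)C | intermediate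
7 | (3S)-1-[(1E)-1-iodoprop-1-en-2-yl]-3-methylcyclopent-1-ene | C[C@@H]1C=C(CC1)/C(C)=C/I | intermediate
8 | 4-chlorobut-2-yn-1-ol | OCC#CCCl | starting material
9 | tert-butyl[(4-chlorobut-2-yn-1-yl)oxy]dimethylsilane | CC(C)(C)[Si](C)(C)OCC#CCCl | intermediate
10 | (4R)-4-[(tert-butyldimethylsilyl)oxy]cyclopent-2-en-1-one | O=C1C=C[C@H](O[Si](C)(C)C(C)(C)C)C1 | starting material
11 | (3S,4R)-4-[(tert-butyldimethylsilyl)oxy]-3-isopropylcyclopentan-1-one (isopropyl trans to silyloxy) | O=C1C[C@@H](C(C)C)[C@H](O[Si](C)(C)C(C)(C)C)C1 | intermediate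
12 | (4S)-4-isopropylcyclopent-2-en-1-one | O=C1C=C[C@H](C(C)C)C1 | intermediate
13 | (4S)-2-iodo-4-isopropylcyclopent-2-en-1-one | O=C1C(I)=C[C@H](C(C)C)C1 | intermediate
14 | (4S)-4-isopropyl-2-methylcyclopent-2-en-1-one | O=C1C(C)=C[C@H](C(C)C)C1 | intermediate
15 | {[(3S,4S)-3-ethenyl-4-isopropyl-2-methylcyclopent-1-en-1-yl]oxy}trimethylsilane | C=C[C@H]1[C@H](C(C)C)CC(O[Si](C)(C)C)=C1C | intermediate
16 | lithium (3S,4S)-3-ethenyl-4-isopropyl-2-methylcyclopent-1-en-1-olate | C=C[C@H]1[C@H](C(C)C)CC(O[Li])=C1C | intermediate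
17 | (2R,3S,4S)-2-{4-[(tert-butyldimethylsilyl)oxy]but-2-yn-1-yl}-3-ethenyl-4-isopropyl-2-methylcyclopentan-1-one | C=C[C@H]1[C@H](C(C)C)CC(=O)[C@]1(C)CC#CCO[Si](C)(C)C(C)(C)C | intermediate
18 | (1S,2R,5S)-2-{4-[(tert-butyldimethylsilyl)oxy]but-2-yn-1-yl}-5-isopropyl-2-methyl-3-oxocyclopentane-1-carbaldehyde | O=C[C@H]1[C@H](C(C)C)CC(=O)[C@]1(C)CC#CCO[Si](C)(C)C(C)(C)C | intermediate
19 | (2R,3S,4S)-2-{4-[(tert-butyldimethylsilyl)oxy]but-2-yn-1-yl}-3-(hydroxymethyl)-4-isopropyl-2-methylcyclopentan-1-one | OC[C@H]1[C@H](C(C)C)CC(=O)[C@]1(C)CC#CCO[Si](C)(C)C(C)(C)C | intermediate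
20 | (2R,3S,4S)-2-{4-[(tert-butyldimethylsilyl)oxy]but-2-yn-1-yl}-3-(iodomethyl)-4-isopropyl-2-methylcyclopentan-1-one | IC[C@H]1[C@H](C(C)C)CC(=O)[C@]1(C)CC#CCO[Si](C)(C)C(C)(C)C | intermediate
21 | {[(1S,2R,5S)-2-{4-[(tert-butyldimethylsilyl)oxy]but-2-yn-1-yl}-5-isopropyl-2-methyl-3-oxocyclopentyl]methyl}(iodo)zinc | I[Zn]C[C@H]1[C@H](C(C)C)CC(=O)[C@]1(C)CC#CCO[Si](C)(C)C(C)(C)C | intermediate
22 | (2R,3S,4S)-2-{4-[(tert-butyldimethylsilyl)oxy]but-2-yn-1-yl}-4-isopropyl-2-methyl-3-{(2E)-3-[(3S)-3-methylcyclopent-1-en-1-yl]but-2-en-1-yl}cyclopentan-1-one | C[C@@H]1C=C(CC1)/C(C)=C/C[C@H]2[C@H](C(C)C)CC(=O)[C@]2(C)CC#CCO[Si](C)(C)C(C)(C)C | intermediate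
23 | (2R,3S,4S)-2-[(2E)-4-[(tert-butyldimethylsilyl)oxy]-3-(tributylstannyl)but-2-en-1-yl]-4-isopropyl-2-methyl-3-{(2E)-3-[(3S)-3-methylcyclopent-1-en-1-yl]but-2-en-1-yl}cyclopentan-1-one | C[C@@H]1C=C(CC1)/C(C)=C/C[C@H]2[C@H](C(C)C)CC(=O)[C@]2(C)C/C=C(/[Sn](CCCC)(CCCC)CCCC)CO[Si](C)(C)C(C)(C)C | intermediate
24 | (2R,3S,4S)-2-[(2Z)-3-{[(tert-butyldimethylsilyl)oxy]methyl}penta-2,4-dien-1-yl]-4-isopropyl-2-methyl-3-{(2E)-3-[(3S)-3-methylcyclopent-1-en-1-yl]but-2-en-1-yl}cyclopentan-1-one | C[C@@H]1C=C(CC1)/C(C)=C/C[C@H]2[C@H](C(C)C)CC(=O)[C@]2(C)C/C=C(/C=C)CO[Si](C)(C)C(C)(C)C | intermediate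
25 | tetracyclic ketone, working numbering 4S,7S,9S,10S,13R,15S,18S: C1=C2 and C5=C6 double bonds, CH2OTBS on C1, methyls on C6, C13, C18, isopropyl on C10, C12 ketone | CC(C)(C)[Si](C)(C)OC/C1=C/C[C@@H]2/C(=C(/C)[C@H]3C[C@H]4[C@H](C(C)C)CC(=O)[C@]4(C)C[C@H]13)CC[C@@H]2C | intermediate
26 | 12R alcohol of 25 (hydroxyl cis to the C13 methyl) | CC(C)(C)[Si](C)(C)OC/C1=C/C[C@@H]2/C(=C(/C)[C@H]3C[C@H]4[C@H](C(C)C)C[C@@H](O)[C@]4(C)C[C@H]13)CC[C@@H]2C | intermediate
27 | tetracyclic diol (CH2OH on C1, 12R hydroxyl, other centres as in 26) | OC/C1=C/C[C@@H]2/C(=C(/C)[C@H]3C[C@H]4[C@H](C(C)C)C[C@@H](O)[C@]4(C)C[C@H]13)CC[C@@H]2C | intermediate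
28 | N-allyl-N-(2-nitrobenzenesulfonyl)hydrazine from 27 (sulfonylated nitrogen on the C1 CH2) | NN(C/C1=C/C[C@@H]2/C(=C(/C)[C@H]3C[C@H]4[C@H](C(C)C)C[C@@H](O)[C@]4(C)C[C@H]13)CC[C@@H]2C)S(=O)(=O)c1ccccc1[N+](=O)[O-] | intermediate
29 | allylic diazene (C1–CH2–N=NH) | N=NC/C1=C/C[C@@H]2/C(=C(/C)[C@H]3C[C@H]4[C@H](C(C)C)C[C@@H](O)[C@]4(C)C[C@H]13)CC[C@@H]2C | intermediate
30 | CNP0510481.1, working numbering 4S,7S,9S,10S,12R,13R,15S,18S: C1 exocyclic methylene, C5=C6 alkene, 12-hydroxyl, methyls on C6, C13, C18, isopropyl on C10 | C=C1CC[C@@H]2/C(=C(/C)[C@H]3C[C@H]4[C@H](C(C)C)C[C@@H](O)[C@]4(C)C[C@H]13)CC[C@@H]2C | target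

Total step count: 16. Longest linear sequence: 12 steps (steps 5 to 16, from 10).

Steps most likely to fail

1. Step 13. The oxidative cyclisation may stall or lose facial control: the tetrasubstituted ring A diene binds nickel weakly, the C18 methyl shields the face that must react, and zerovalent nickel can be drained by oxidative cyclisation of a diene with the ring D ketone. The fallback sets out from 24 and removes the carbonyl from play. Silylation (TMSOTf, Et3N, CH2Cl2, −78 °C; only C11 can be enolised) should give the trimethylsilyl enol ether of 24 F1. The same nickel-catalysed cycloaddition on this substrate should give the trimethylsilyl enol ether of 25 F2. K2CO3 in MeOH then unmasks the ketone without touching the primary silyl ether, and the route is rejoined at 25.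

2. Step 12. Tin may be delivered to the wrong alkyne carbon, and the one-pot Stille stage may suffer protodestannylation or homocoupling. The fallback sets out from 22 and is stepwise. Hydrostannation alone is run and 23 is isolated, with chromatographic removal of the regioisomer. Iododestannylation (I2, CH2Cl2, 0 °C) should give the E alkenyl iodide F3. Suzuki–Miyaura coupling with vinylboronic acid pinacol ester (Pd(dppf)Cl2, K3PO4, THF/H2O) returns to the route at 24.

3. Step 11. Zinc insertion may be incomplete, or the β-branched alkylzinc may be protonated or transmetallate slowly, so that 20 is simply reduced. The fallback sets out from 20 and 7 and joins the two iodides directly by nickel-catalysed reductive cross-electrophile coupling (NiBr2(dme), 4,4'-di-tert-butyl-2,2'-bipyridine, Mn powder, NaI, DMPU), without a preformed organometallic. It comes back at 22 and makes no new compound (F0).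

Further compounds
F1 | step 13 | trimethylsilyl enol ether of 24 (C11=C12–OSiMe3, all stereocentres as in 24) | C[C@@H]1C=C(CC1)/C(C)=C/C[C@H]2[C@H](C(C)C)C=C(O[Si](C)(C)C)[C@]2(C)C/C=C(/C=C)CO[Si](C)(C)C(C)(C)C
F2 | step 13 | trimethylsilyl enol ether of 25 (C11=C12–OSiMe3, all stereocentres as in 25) | CC(C)(C)[Si](C)(C)OC/C1=C/C[C@@H]2/C(=C(/C)[C@H]3C[C@H]4[C@H](C(C)C)C=C(O[Si](C)(C)C)[C@]4(C)C[C@H]13)CC[C@@H]2C
F3 | step 12 | (2R,3S,4S)-2-[(2E)-4-[(tert-butyldimethylsilyl)oxy]-3-iodobut-2-en-1-yl]-4-isopropyl-2-methyl-3-{(2E)-3-[(3S)-3-methylcyclopent-1-en-1-yl]but-2-en-1-yl}cyclopentan-1-one | C[C@@H]1C=C(CC1)/C(C)=C/C[C@H]2[C@H](C(C)C)CC(=O)[C@]2(C)C/C=C(/I)CO[Si](C)(C)C(C)(C)C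
F0 | step 11 | none | none
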